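Ring A (C1 butyryl; C2, C4, C6 OH; C3, C5 bridge CH2) is cut at C5–C6 and C1–C2. The feature exploited is its polyketide pattern: oxygen on every second carbon and identical ring B benzyl groups on C3 and C5. The run C2–C5, bridges included, therefore maps onto two head-to-tail molecules of a single 3-arylpropanoate. C6, C1 and the side-chain ketone map onto a 3-oxohexanoyl unit. In one operation the α,γ-dianion of keto ester 7 is acylated at C5 by the enolate salt of 8, and the resulting triketo ester folds into aromatic ring A. Precursor 7 is methyl 2-(arylmethyl)-3-oxo-5-arylpentanoate, aryl = 2,4,6-trimethoxy-3-methylphenyl, C3' still unsubstituted.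

Key step: step 5

Assumption: the target has no stereocentre, so none has to be set; 7, 11 and the fallback carbinol are handled as mixtures of stereoisomers and keto–enol tautomers. Rings B are labelled C1' (bridge), C2', C3' (butyryl), C4', C5' (CH3), C6' (OCH3).

Step 1
Reactants: 1 2,4,6-trimethoxytoluene
Product: 3 2,4,6-trimethoxy-3-methylbenzaldehyde, via aryl iminium chloride 2 (not isolated)
Conditions: POCl3 (1.2 equiv), DMF, 0 °C → rt; then ice–water
Reagents that add atoms: N,N-dimethylformamide CN(C)C=O; water O
Why: Vilsmeier–Haack formylation is dependable on phloroglucinol ethers, the two open ring positions of 1 are equivalent so only one aldehyde can form, and the electron-poor iminium group blocks a second attack.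

Step 2
Reactants: 3 2,4,6-trimethoxy-3-methylbenzaldehyde; 4 methyl (triphenylphosphoranylidene)acetate
Product: 5 methyl (E)-3-(2,4,6-trimethoxy-3-methylphenyl)prop-2-enoate
Conditions: toluene, reflux
Reagents that add atoms: none
Why: Wittig olefination with a stabilised ylide copes with the electron-rich, doubly ortho-substituted aldehyde at reflux, supplies the methyl ester directly, and its E preference does not matter because the alkene is reduced next.

Step 3
Reactants: 5 methyl (E)-3-(2,4,6-trimethoxy-3-methylphenyl)prop-2-enoate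
Product: 6 methyl 3-(2,4,6-trimethoxy-3-methylphenyl)propanoate
Conditions: H2 (1 atm), 10% Pd/C, EtOAc, rt
Reagents that add atoms: none
Why: Heterogeneous catalytic hydrogenation saturates the conjugated alkene and leaves the aryl methyl ethers, ester and arene untouched, since no benzylic C–O or C–halogen bond is present.

Step 4
Reactants: 6 methyl 3-(2,4,6-trimethoxy-3-methylphenyl)propanoate (two molecules)
Product: 7 methyl 3-oxo-5-(2,4,6-trimethoxy-3-methylphenyl)-2-[(2,4,6-trimethoxy-3-methylphenyl)methyl]pentanoate (racemic)
Conditions: NaH (1.1 equiv per mol of 6), MeOH (cat.), THF, reflux; then 1 M HCl, 0 °C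
Reagents that add atoms: none
Why: Claisen self-condensation of a single ester can give only one β-keto ester, is driven by irreversible deprotonation of the C–H left between the two carbonyls, and forms its one stereocentre as a labile racemate that step 5 erases.

Step 5
Reactants: 7 methyl 3-oxo-5-(2,4,6-trimethoxy-3-methylphenyl)-2-[(2,4,6-trimethoxy-3-methylphenyl)methyl]pentanoate; 8 methyl 3-oxohexanoate
Product: 12 1-{2,4,6-trihydroxy-3,5-bis[(2,4,6-trimethoxy-3-methylphenyl)methyl]phenyl}butan-1-one, via dianion 9 (not isolated), via sodium enolate 10 (not isolated), via triketo ester 11 (not isolated)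
Conditions: 7, NaH (1.05 equiv), THF, 0 °C; LiN(i-Pr)2 (2.1 equiv), −78 → 0 °C; add 10 [from 8 (2 equiv), NaH (2 equiv), THF, 0 °C] at −78 °C, → 0 °C; MeOH, then Mg(OMe)2 (4 equiv, in MeOH), rt → 50 °C; 1 M HCl
Reagents that add atoms: none
Why: NaH removes C3–H of 7 and LiN(i-Pr)2 removes one C5–H, giving dianion 9, whose C5 carbon is the most nucleophilic site; C5 adds to the ester carbonyl C6 of salt 10, whose ketone is masked as the enolate, methoxide leaves (bond C5–C6), and the second equivalent of amide absorbs the C5–H that acylation makes acidic, so 11 sits in the flask as its polyanion. Once MeOH has discharged the strong base, Mg(OMe)2 chelates the chain and ionises only doubly flanked carbons, so C1 attacks the ester carbonyl C2, methoxide leaves (bond C1–C2), and the 2-acylcyclohexane-1,3,5-trione tautomerises to the ring A phenolate, an irreversible sink. The closest known reaction types are the acylation of β-keto ester α,γ-dianions by salts of β-keto esters and the Claisen (Dieckmann-type) cyclisation of 3,5,7-triketo esters to acylphloroglucinols under magnesium alkoxide. Ring A closes 6-exo-trig at the ester carbonyl, enolexo if the enolate is drawn towards the butyryl carbonyl and enolendo if drawn towards C6, and both modes are favoured for a six-membered ring. No stereocentre is created, and the labile centres at C3 and C5 vanish on aromatisation. The step needs Claisen over aldol folding, C- over O-attack and cross- over self-coupling: an aldol of C3 onto the butyryl carbonyl would leave C3 quaternary and so stays reversible, a 2-pyranone from O-attack is reopened by methoxide, the propyl CH2 is not ionised by Mg(OMe)2, the fully substituted enolate ester of 7 is a poor acceptor, and the amide base (unlike an alkyllithium) spares the C3'–H between two methoxy groups.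

Step 6
Reactants: 12 1-{2,4,6-trihydroxy-3,5-bis[(2,4,6-trimethoxy-3-methylphenyl)methyl]phenyl}butan-1-one; 13 butanoic anhydride
Product: 15 1-{3,5-bis[(3-butanoyl-2,4,6-trimethoxy-5-methylphenyl)methyl]-2,4,6-trihydroxyphenyl}butan-1-one, via ring A tributanoate 14 (not isolated)
Conditions: 13 (8 equiv), Sc(OTf)3 (0.2 equiv), MeNO2, 50 °C; concentrate; K2CO3 (4 equiv), MeOH, rt; 1 M HCl
Reagents that add atoms: none
Why: Triflate-catalysed Friedel–Crafts acylation can strike only C3' of each ring B, the sole open arene carbon (activated by three methoxy groups), while the same catalyst first esterifies the three ring A phenols and so shuts off ipso-protonation of ring A and loss of the bridges, and the aryl esters then fall to carbonate methanolysis, which cannot exchange bridges because rings B carry no free phenol.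

Step 7
Reactants: 15 1-{3,5-bis[(3-butanoyl-2,4,6-trimethoxy-5-methylphenyl)methyl]-2,4,6-trihydroxyphenyl}butan-1-one
Product: 16 1-{3,5-bis[(3-butanoyl-2,4-dihydroxy-6-methoxy-5-methylphenyl)methyl]-2,4,6-trihydroxyphenyl}butan-1-one (CNP0264591.0)
Conditions: BCl3 (1 M in CH2Cl2, 12 equiv), CH2Cl2, −78 → 0 °C; ice, 1 M HCl (no basic wash)
Reagents that add atoms: none
Why: In this chelation-directed aryl methyl ether cleavage, BCl3 held by each C3' ketone activates the flanking C2' and C4' ethers through six-membered boron chelates, whereas the C6' ether para to the ketone has no anchor and plain aryl methyl ethers resist BCl3 at or below 0 °C, and the base-free work-up avoids quinone-methide exchange of the bridges.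

Compound list
1 | 2,4,6-trimethoxytoluene | Cc1c(OC)cc(OC)cc1OC | starting material
2 | N,N-dimethyl-1-(2,4,6-trimethoxy-3-methylphenyl)methaniminium chloride | C[N+](C)=Cc1c(OC)cc(OC)c(C)c1OC.[Cl-] | intermediate
3 | 2,4,6-trimethoxy-3-methylbenzaldehyde | O=Cc1c(OC)cc(OC)c(C)c1OC | intermediate
4 | methyl (triphenylphosphoranylidene)acetate | COC(=O)C=P(c1ccccc1)(c1ccccc1)c1ccccc1 | starting material
5 | methyl (E)-3-(2,4,6-trimethoxy-3-methylphenyl)prop-2-enoate | COC(=O)/C=C/c1c(OC)cc(OC)c(C)c1OC | intermediate
6 | methyl 3-(2,4,6-trimethoxy-3-methylphenyl)propanoate | COC(=O)CCc1c(OC)cc(OC)c(C)c1OC | intermediate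
7 | methyl 3-oxo-5-(2,4,6-trimethoxy-3-methylphenyl)-2-[(2,4,6-trimethoxy-3-methylphenyl)methyl]pentanoate (racemic) | COC(=O)C(Cc1c(OC)cc(OC)c(C)c1OC)C(=O)CCc1c(OC)cc(OC)c(C)c1OC | intermediate
8 | methyl 3-oxohexanoate | CCCC(=O)CC(=O)OC | starting material
9 | sodium lithium α,γ-dianion (bis-enolate) of 7 | [Na+].[Li+].COC([O-])=C(Cc1c(OC)cc(OC)c(C)c1OC)C([O-])=CCc1c(OC)cc(OC)c(C)c1OC | intermediate
10 | sodium enolate of methyl 3-oxohexanoate | [Na+].CCCC([O-])=CC(=O)OC | intermediate
11 | methyl 3,5,7-trioxo-2,4-bis[(2,4,6-trimethoxy-3-methylphenyl)methyl]decanoate (epimer and tautomer mixture) | CCCC(=O)CC(=O)C(Cc1c(OC)cc(OC)c(C)c1OC)C(=O)C(Cc1c(OC)cc(OC)c(C)c1OC)C(=O)OC | intermediate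
12 | 1-{2,4,6-trihydroxy-3,5-bis[(2,4,6-trimethoxy-3-methylphenyl)methyl]phenyl}butan-1-one | CCCC(=O)c1c(O)c(Cc2c(OC)cc(OC)c(C)c2OC)c(O)c(Cc2c(OC)cc(OC)c(C)c2OC)c1O | intermediate
13 | butanoic anhydride | CCCC(=O)OC(=O)CCC | starting material
14 | 2-butanoyl-4,6-bis[(3-butanoyl-2,4,6-trimethoxy-5-methylphenyl)methyl]benzene-1,3,5-triyl tributanoate | CCCC(=O)c1c(OC(=O)CCC)c(Cc2c(OC)c(C(=O)CCC)c(OC)c(C)c2OC)c(OC(=O)CCC)c(Cc2c(OC)c(C(=O)CCC)c(OC)c(C)c2OC)c1OC(=O)CCC | intermediate
15 | 1-{3,5-bis[(3-butanoyl-2,4,6-trimethoxy-5-methylphenyl)methyl]-2,4,6-trihydroxyphenyl}butan-1-one | CCCC(=O)c1c(O)c(Cc2c(OC)c(C(=O)CCC)c(OC)c(C)c2OC)c(O)c(Cc2c(OC)c(C(=O)CCC)c(OC)c(C)c2OC)c1O | intermediate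
16 | 1-{3,5-bis[(3-butanoyl-2,4-dihydroxy-6-methoxy-5-methylphenyl)methyl]-2,4,6-trihydroxyphenyl}butan-1-one (CNP0264591.0) | CCCC(=O)c1c(O)c(Cc2c(O)c(C(=O)CCC)c(O)c(C)c2OC)c(O)c(Cc2c(O)c(C(=O)CCC)c(O)c(C)c2OC)c1O | target

Total step count: 7. Longest linear sequence: 7 (steps 1–7).

Steps most likely to fail

Step 5. Enolate 10 is not inert to base: it keeps removable protons on its own C4, and the diisopropylamine in the flask can ferry protons between 9 and 10. Donor and acceptor roles may therefore blur, which leads to self-coupling of the C6 unit and return of unchanged 7. In addition, a hindered secondary carbanion must attack an ester carbonyl that is damped by enolate conjugation, and lactonisation may compete in the closing phase.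
The fallback sets out from 7 and 8 and rejoins the route at 11. It replaces the one-pot polyanion coupling by a stepwise, protecting-group-based assembly.
- Ethylene glycol, TsOH (cat.) and toluene with a water separator convert 8 into methyl 2-(2-propyl-1,3-dioxolan-2-yl)acetate F1. This ester has no enolate charge beside its carbonyl and no free ketone.
- Dianion 9, made as in step 5, is acylated by F1 at −78 → 0 °C (ester acylation of a β-keto ester dianion). The product is isolated as methyl 3,5-dioxo-6-(2-propyl-1,3-dioxolan-2-yl)-2,4-bis[(2,4,6-trimethoxy-3-methylphenyl)methyl]hexanoate F2.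
- 1 M HCl in THF at rt removes the dioxolane and gives 11, now as an isolated compound. Mg(OMe)2 in MeOH then closes it to 12 in a separate flask.

Step 6. Substitution in the crowded pocket between two methoxy groups may stall after one ring. Acid may also break an aryl–CH2 bond before ring A is fully esterified.
The fallback sets out from 12 and rejoins at 15. It builds the ketone with a small electrophile followed by a nucleophile instead of an acylium species.
- Vilsmeier–Haack reaction (POCl3, DMF, 0 °C → rt), as used on the same ring type in step 1, gives the bis(iminium) dichloride of 12 F3.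
- Water hydrolyses this salt to 1-{3,5-bis[(3-formyl-2,4,6-trimethoxy-5-methylphenyl)methyl]-2,4,6-trihydroxyphenyl}butan-1-one F4.
- Excess n-PrMgBr in THF at 0 °C first converts the ring A phenols into magnesium phenoxides, which shield the ring A ketone. It then adds to both aldehydes to give 1-{3,5-bis[(3-(1-hydroxybutyl)-2,4,6-trimethoxy-5-methylphenyl)methyl]-2,4,6-trihydroxyphenyl}butan-1-one F5 as its magnesium alkoxide. F5 is a diastereomer mixture, which is of no consequence.
- Benzaldehyde added to the same flask accepts hydride (magnesium-alkoxide Oppenauer oxidation) and should deliver 15 without any oxidant that could attack ring A.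

Step 7. Ether cleavage may run unevenly. The second ether beside each ketone may lag while the crowded C6' ether begins to cleave, and this is aggravated because the free phenols and chelating ketone of ring A tie up BCl3. The bridges may also exchange once rings A and B both carry free phenols in a Lewis acidic medium.
The fallback sets out from 14, which is isolated instead of being methanolysed, and rejoins at 16. It reverses the order of deprotection so that ring A stays electron-poor and non-coordinating during the cleavage.
- BCl3 in CH2Cl2 at −78 → 0 °C acts on 14 to give 2-butanoyl-4,6-bis[(3-butanoyl-2,4-dihydroxy-6-methoxy-5-methylphenyl)methyl]benzene-1,3,5-triyl tributanoate F6.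
- The three activated aryl esters are then removed by acid-catalysed transesterification (HCl in MeOH, rt), again without base.

Further compounds
F1 | step 5 | methyl 2-(2-propyl-1,3-dioxolan-2-yl)acetate | CCCC1(CC(=O)OC)OCCO1
F2 | step 5 | methyl 3,5-dioxo-6-(2-propyl-1,3-dioxolan-2-yl)-2,4-bis[(2,4,6-trimethoxy-3-methylphenyl)methyl]hexanoate | CCCC1(CC(=O)C(Cc2c(OC)cc(OC)c(C)c2OC)C(=O)C(Cc2c(OC)cc(OC)c(C)c2OC)C(=O)OC)OCCO1
F3 | step 6 | bis(iminium) dichloride of 12 (C3'-CH=NMe2+ on both rings B) | CCCC(=O)c1c(O)c(Cc2c(OC)c(C=[N+](C)C)c(OC)c(C)c2OC)c(O)c(Cc2c(OC)c(C=[N+](C)C)c(OC)c(C)c2OC)c1O.[Cl-].[Cl-]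
F4 | step 6 | 1-{3,5-bis[(3-formyl-2,4,6-trimethoxy-5-methylphenyl)methyl]-2,4,6-trihydroxyphenyl}butan-1-one | CCCC(=O)c1c(O)c(Cc2c(OC)c(C=O)c(OC)c(C)c2OC)c(O)c(Cc2c(OC)c(C=O)c(OC)c(C)c2OC)c1O
F5 | step 6 | 1-{3,5-bis[(3-(1-hydroxybutyl)-2,4,6-trimethoxy-5-methylphenyl)methyl]-2,4,6-trihydroxyphenyl}butan-1-one (diastereomer mixture) | CCCC(=O)c1c(O)c(Cc2c(OC)c(C(O)CCC)c(OC)c(C)c2OC)c(O)c(Cc2c(OC)c(C(O)CCC)c(OC)c(C)c2OC)c1O
F6 | step 7 | 2-butanoyl-4,6-bis[(3-butanoyl-2,4-dihydroxy-6-methoxy-5-methylphenyl)methyl]benzene-1,3,5-triyl tributanoate | CCCC(=O)c1c(OC(=O)CCC)c(Cc2c(O)c(C(=O)CCC)c(O)c(C)c2OC)c(OC(=O)CCC)c(Cc2c(O)c(C(=O)CCC)c(O)c(C)c2OC)c1OC(=O)CCC
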